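**Retrosynthetic overview**

1. Metachromin E is taken back to the bis-silyl ether of its chromene-5,8-diol and then to chroman-5,8-diol 29; C3=C4 is introduced by DDQ and the quinone is revealed last.
2. Feature used: in the ring C4a–C5–C6–C7–C8–C8a the quinone oxygens sit on C5 and C8, the methoxy on C6 (para to the ether-bearing C8a) and hydrogen on C7. A 3-methoxycyclobutenedione already holds this C5–C6(OMe)–C7(H)–C8 unit, so the carbocycle is cut at C4a–C5 and C8–C8a.
3. C8–C8a and the carbocycle come from thermal ring expansion of cyclobutenone 26; C4a–C5 comes from adding the 5-lithiodihydropyran (from bromide 21) to methyl semisquarate 24.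
4. The dihydropyran ring comes from δ-lactol 17 (hydroformylation of tertiary homoallylic alcohol 15); C2 is set by catalytic asymmetric allylboration of methyl ketone 13.
5. Ring A with both stereocentres comes from 2,6-dimethylcyclohexanone by chiral-imine Michael addition, Robinson annulation to trans-octalone 7, ozonolysis and methylenation. Ring order: ring A, dihydropyran ring, cyclobutene (temporary), carbocyclic quinone ring last.

Key step: step 14

Remark (assumption): (R)-3,3'-dibromo-1,1'-bi-2-naphthol is assumed to send allyl to the Re face of ketone 13, the long arm taking the place an aryl group takes in aryl methyl ketones; if a model ketone shows the opposite sense, the (S)-diol is used with nothing else changed.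
Remark (assumption): allyldiisopropoxyborane 14 is taken as purchasable; otherwise it is made in one operation from allylmagnesium bromide and B(O-i-Pr)3.
Shorthand in names: "A-ethyl" = 2-[(1R,3R)-1,3-dimethyl-2-methylidenecyclohexyl]ethyl; "oxo-A" = (1R,3R)-1,3-dimethyl-2-oxocyclohexyl.

**Route**

Step 1
Reactants: 1 2,6-dimethylcyclohexanone (commercial cis/trans mixture); 2 (S)-1-phenylethylamine
Product: 3 (1S)-N-(2,6-dimethylcyclohexylidene)-1-phenylethanamine (ring epimers)
Conditions: cat. TsOH, toluene, reflux, Dean–Stark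
Reagents that add atoms: none
Why: Acid-catalysed imine condensation driven by azeotropic removal of water; the ring stereocentres need no control, since one becomes sp2 in the reacting enamine tautomer and the other is equilibrated in step 3.

Step 2
Reactants: 3 imine; 4 methyl vinyl ketone
Product: 6 (2R)-2,6-dimethyl-2-(3-oxobutyl)cyclohexan-1-one (C6 epimers), via Michael adduct imine 5 (not isolated)
Conditions: THF, 25–40 °C, 3–5 d; then 20% aq AcOH, rt
Reagents that add atoms: water, O
Why: Deracemising Michael addition of a chiral imine through its secondary enamine tautomer (aza-ene-type cyclic transition state with internal N–H transfer), in which the enone should approach the face anti to the phenyl group of the (S)-auxiliary and set the quaternary carbon as R, as the same auxiliary does with 2-methylcyclohexanone; mild acid then hydrolyses the imine.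

Step 3
Reactants: 6 diketone
Product: 7 (4aR,8R)-4a,8-dimethyl-4,4a,5,6,7,8-hexahydronaphthalen-2(3H)-one
Conditions: NaOMe, MeOH, 65 °C, until the C8 epimers have equilibrated
Reagents that add atoms: none
Why: Intramolecular aldol condensation completing a Robinson annulation; under the equilibrating base the C8 methyl (γ-position, epimerisable through the dienolate) should settle equatorial and trans to the axial angular methyl, as 6-methyl steroid enones settle in the 6α form, which fixes the second ring A centre as 8R by thermodynamic control.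

Step 4
Reactants: 7 octalone
Product: 9 3-(oxo-A)propanoic acid, via 2-oxoaldehyde 8 (not isolated)
Conditions: O3, EtOAc/AcOH, −20 °C; then 30% H2O2, rt
Reagents that add atoms: ozone, [O-][O+]=O; hydrogen peroxide, OO
Why: Ozonolysis of the enone C1=C8a bond with oxidative work-up, which excises C1 and returns ring A as a ketone carrying the propanoic acid arm; no base is present, so the CH(CH3) centre next to the new ketone should keep its configuration.

Step 5
Reactants: 9 keto acid
Product: 10 methyl 3-(oxo-A)propanoate
Conditions: MeI, KHCO3, DMF, rt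
Reagents that add atoms: iodomethane, CI
Why: SN2 esterification of the carboxylate under bicarbonate, a base too weak to enolise the hindered ketone.

Step 6
Reactants: 10 keto ester
Product: 11 methyl 3-[(1R,3R)-1,3-dimethyl-2-methylidenecyclohexyl]propanoate
Conditions: Zn, CH2Br2, TiCl4, THF/CH2Cl2, 0 °C → rt
Reagents that add atoms: dibromomethane, BrCBr
Why: Takai–Lombardo methylenation with a non-basic zinc/titanium methylene reagent, chosen because it converts enolisable α-branched ketones without epimerisation and leaves esters untouched.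

Step 7
Reactants: 11 alkene ester
Product: 13 4-[(1R,3R)-1,3-dimethyl-2-methylidenecyclohexyl]butan-2-one, via Weinreb amide 12 (not isolated)
Conditions: MeNHOMe·HCl, i-PrMgCl, THF, −20 °C; then MeMgBr, 0 °C; aq NH4Cl
Reagents that add atoms: N,O-dimethylhydroxylamine hydrochloride, CNOC.Cl (atoms stay in 12 only); methylmagnesium bromide, C[Mg]Br
Why: Weinreb ketone synthesis run in one flask: the magnesium amide converts the ester to the N-methoxy-N-methylamide, whose chelated tetrahedral adduct with MeMgBr stops at the ketone.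

Step 8
Reactants: 13 methyl ketone; 14 allyldiisopropoxyborane
Product: 15 (4S)-6-[(1R,3R)-1,3-dimethyl-2-methylidenecyclohexyl]-4-methylhex-1-en-4-ol
Conditions: (R)-3,3'-dibromo-1,1'-bi-2-naphthol (15 mol %), PhCF3/toluene 3:1, −35 °C; aq NaHCO3
Reagents that add atoms: none
Why: Chiral-diol-catalysed asymmetric allylboration of a ketone through a closed chair transition state (the mixed binaphthol boronate is the reactive species), in which the long arm sits pseudo-equatorial and methyl pseudo-axial, so that the (R)-diol should deliver allyl to the Re face and give the 4S carbinol; the ring A centres are too remote to interfere.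

Step 9
Reactants: 15 homoallylic alcohol
Product: 17 (6R)-6-(A-ethyl)-6-methyloxan-2-ol (both anomers), via hydroxy aldehyde 16 (not isolated)
Conditions: Rh(acac)(CO)2 (1 mol %), BIPHEPHOS (2 mol %), CO/H2 1:1 (10 bar), toluene, 60 °C
Reagents that add atoms: carbon monoxide, [C-]#[O+]
Why: Linear-selective rhodium-catalysed hydroformylation of the monosubstituted alkene, followed by spontaneous 6-exo-trig hemiacetalisation of the δ-hydroxy aldehyde; the hindered 1,1-disubstituted ring A alkene should not react.

Step 10
Reactants: 17 lactol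
Product: 19 (2R)-2-(A-ethyl)-2-methyl-3,4-dihydro-2H-pyran, via anomeric mesylate 18 (not isolated)
Conditions: MsCl, Et3N, CH2Cl2, 0 → 40 °C
Reagents that add atoms: methanesulfonyl chloride, CS(=O)(=O)Cl (atoms stay in 18 only)
Why: Base-buffered dehydration of a 2-deoxy lactol (ionisation of the anomeric mesylate to the oxocarbenium ion, then loss of the C5 proton), the glycal-type elimination, which avoids acid and so protects the exocyclic alkene from isomerisation.

Step 11
Reactants: 19 dihydropyran
Product: 21 (2S)-5-bromo-2-(A-ethyl)-2-methyl-3,4-dihydro-2H-pyran, via dibromide 20 (not isolated)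
Conditions: Br2 (1.0 equiv), CH2Cl2, −78 °C; then Et3N, −78 °C → rt
Reagents that add atoms: bromine, BrBr
Why: Electrophilic bromination of the enol ether followed by dehydrobromination (loss of the anomeric bromide and the C5 proton), the usual route to β-bromo enol ethers; at −78 °C one equivalent of Br2 should be consumed by the far more nucleophilic enol ether before the ring A alkene is touched.

Step 12
Reactants: 22 dimethyl squarate
Product: 24 3-methoxycyclobut-3-ene-1,2-dione, via hydroxycyclobutenone 23 (not isolated)
Conditions: LiAlH(O-t-Bu)3, THF, −78 → −20 °C; then 6 M HCl, CH2Cl2, 0 °C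
Reagents that add atoms: none
Why: 1,2-Reduction of one squarate carbonyl by the bulky hydride, then acid-induced transposition with loss of methanol, the established semisquarate synthesis.

Step 13
Reactants: 21 bromodihydropyran; 24 3-methoxycyclobut-3-ene-1,2-dione
Product: 26 4-hydroxy-3-methoxy-4-[(2S)-2-(A-ethyl)-2-methyl-3,4-dihydro-2H-pyran-5-yl]cyclobut-2-en-1-one (either carbinol epimer), via alkenyllithium 25 (not isolated)
Conditions: t-BuLi (2.0 equiv), Et2O, −78 °C; cannula into 24 (1.3 equiv), THF, −78 °C; aq NH4Cl at −78 °C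
Reagents that add atoms: tert-butyllithium, [Li]C(C)(C)C (lithium stays in 25 only)
Why: Bromine–lithium exchange and 1,2-addition of the alkenyllithium to the cyclobutenedione, in which the carbonyl next to the methoxy-bearing carbon is a strained ketone while the other is deactivated as a vinylogous ester, so attack should place OMe beside the carbinol carbon (future C6, not C7); the reagent is held at −78 °C because its C–Li bond lies antiperiplanar to the ring C–O bond, and the carbinol centre formed unselectively is lost in step 14.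

Step 14
Reactants: 26 cyclobutenone
Product: 29 (2S)-2-(A-ethyl)-6-methoxy-2-methyl-3,4-dihydro-2H-chromene-5,8-diol, via dienylketene 27 (not isolated), via cyclohexadienone 28 (not isolated)
Conditions: degassed toluene (0.02 M), 110 °C, argon; concentrated and used at once
Reagents that add atoms: none
Why: Thermal Moore rearrangement: conrotatory 4π opening of the C1–C4 bond of the cyclobutenone gives dienylketene 27, the hydroxyl rotating outward so that the dihydropyranyl group lies cis to the ketene. The ketene carbon then bonds to C6 of the dihydropyran (C8a of the chroman) in a thermally allowed disrotatory 6π electrocyclisation, which forms C8–C8a and closes the six-membered carbocycle as dienone 28, and enolisation aromatises it to the hydroquinone. The closest precedent is the same ring expansion of squarate-derived 4-alkenyl-4-hydroxycyclobutenones, including those made from 2-lithiated cyclic enol ethers. No stereocentre is created (the carbinol centre and the transient C8a centre both become sp2), and C2 and ring A are spectators. The selectivity needed is regiochemical (OMe on C6, H on C7) and is already written into 26, because the carbinol carbon becomes C5 and its methoxy-bearing neighbour becomes C6; the other requirement, outward rotation of OH (inward rotation would lead to a butenolide), is secured by the donor character of the hydroxyl. Strain release and aromatisation drive the step, and dilute degassed conditions protect the ketene and the air-sensitive product.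

Step 15
Reactants: 29 hydroquinone
Product: 30 (2S)-5,8-bis{[tert-butyl(dimethyl)silyl]oxy}-2-(A-ethyl)-6-methoxy-2-methyl-3,4-dihydro-2H-chromene
Conditions: TBSOTf, 2,6-lutidine, CH2Cl2, 0 °C
Reagents that add atoms: tert-butyldimethylsilyl trifluoromethanesulfonate, CC(C)(C)[Si](C)(C)OS(=O)(=O)C(F)(F)F
Why: Silyl ether formation on both phenols; silyl is preferred to methyl because the C5/C8 hydroquinone can then be released without an oxidant, whereas oxidative demethylation of a 5,6,8-trimethoxy arene could equally engage the C6–OMe/C8a–O para pair and open the pyran ring.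

Step 16
Reactants: 30 bis-silyl ether
Product: 31 (2S)-5,8-bis{[tert-butyl(dimethyl)silyl]oxy}-2-(A-ethyl)-6-methoxy-2-methyl-2H-chromene
Conditions: DDQ (1.3 equiv), benzene, 60 °C, dark, argon
Reagents that add atoms: none
Why: DDQ dehydrogenation of a chroman to a 2H-chromene (hydride abstraction from benzylic C4 gives a cation stabilised by O1 and the C5 silyloxy group, then loss of the C3 proton), run in the dark at moderate temperature because a 2H-chromene can epimerise at C2 by reversible electrocyclic ring opening.

Step 17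
Reactants: 31 chromene bis-silyl ether
Product: 33 metachromin E [(2S)-2-(A-ethyl)-6-methoxy-2-methyl-2H-chromene-5,8-dione], via chromene hydroquinone 32 (not isolated)
Conditions: Bu4NF, AcOH, THF, 0 °C, dark; then PhI(OAc)2 (1.1 equiv), 0 °C
Reagents that add atoms: none
Why: Buffered fluoride desilylation followed by two-electron oxidation of the free C5/C8 hydroquinone with the hypervalent iodine reagent, conditions under which the chromene, the vinylogous ester and the exocyclic alkene should be left alone.

**Compound list**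

1 | 2,6-dimethylcyclohexanone (cis/trans mixture) | CC1CCCC(C)C1=O | starting material
2 | (S)-1-phenylethylamine | C[C@H](N)c1ccccc1 | starting material
3 | (1S)-N-(2,6-dimethylcyclohexylidene)-1-phenylethanamine | C[C@H](N=C1C(C)CCCC1C)c1ccccc1 | intermediate
4 | methyl vinyl ketone | C=CC(C)=O | starting material
5 | 4-[(1R)-1,3-dimethyl-2-{[(1S)-1-phenylethyl]imino}cyclohexyl]butan-2-one | C[C@H](N=C1C(C)CCC[C@]1(C)CCC(C)=O)c1ccccc1 | intermediate (not isolated)
6 | (2R)-2,6-dimethyl-2-(3-oxobutyl)cyclohexan-1-one (C6 epimers) | O=C1C(C)CCC[C@]1(C)CCC(C)=O | intermediate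
7 | (4aR,8R)-4a,8-dimethyl-4,4a,5,6,7,8-hexahydronaphthalen-2(3H)-one | O=C1C=C2[C@H](C)CCC[C@]2(C)CC1 | intermediate
8 | 4-[(1R,3R)-1,3-dimethyl-2-oxocyclohexyl]-2-oxobutanal | O=C1[C@H](C)CCC[C@]1(C)CCC(=O)C=O | intermediate (not isolated)
9 | 3-[(1R,3R)-1,3-dimethyl-2-oxocyclohexyl]propanoic acid | O=C1[C@H](C)CCC[C@]1(C)CCC(=O)O | intermediate
10 | methyl 3-[(1R,3R)-1,3-dimethyl-2-oxocyclohexyl]propanoate | O=C1[C@H](C)CCC[C@]1(C)CCC(=O)OC | intermediate
11 | methyl 3-[(1R,3R)-1,3-dimethyl-2-methylidenecyclohexyl]propanoate | C=C1[C@H](C)CCC[C@]1(C)CCC(=O)OC | intermediate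
12 | N-methoxy-N-methyl-3-[(1R,3R)-1,3-dimethyl-2-methylidenecyclohexyl]propanamide | C=C1[C@H](C)CCC[C@]1(C)CCC(=O)N(C)OC | intermediate (not isolated)
13 | 4-[(1R,3R)-1,3-dimethyl-2-methylidenecyclohexyl]butan-2-one | C=C1[C@H](C)CCC[C@]1(C)CCC(C)=O | intermediate
14 | allyldiisopropoxyborane | C=CCB(OC(C)C)OC(C)C | starting material
15 | (4S)-6-[(1R,3R)-1,3-dimethyl-2-methylidenecyclohexyl]-4-methylhex-1-en-4-ol | C=C1[C@H](C)CCC[C@]1(C)CC[C@](C)(O)CC=C | intermediate
16 | (5R)-7-[(1R,3R)-1,3-dimethyl-2-methylidenecyclohexyl]-5-hydroxy-5-methylheptanal | C=C1[C@H](C)CCC[C@]1(C)CC[C@](C)(O)CCCC=O | intermediate (not isolated)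
17 | (6R)-6-(A-ethyl)-6-methyloxan-2-ol (both anomers) | C=C1[C@H](C)CCC[C@]1(C)CC[C@@]1(C)CCCC(O)O1 | intermediate
18 | (6R)-6-(A-ethyl)-6-methyloxan-2-yl methanesulfonate | C=C1[C@H](C)CCC[C@]1(C)CC[C@@]1(C)CCCC(OS(C)(=O)=O)O1 | intermediate (not isolated)
19 | (2R)-2-(A-ethyl)-2-methyl-3,4-dihydro-2H-pyran | C=C1[C@H](C)CCC[C@]1(C)CC[C@@]1(C)CCC=CO1 | intermediate
20 | (6S)-2,3-dibromo-6-(A-ethyl)-6-methyloxane (trans-dibromide, C2/C3 unassigned) | C=C1[C@H](C)CCC[C@]1(C)CC[C@@]1(C)CCC(Br)C(Br)O1 | intermediate (not isolated)
21 | (2S)-5-bromo-2-(A-ethyl)-2-methyl-3,4-dihydro-2H-pyran | C=C1[C@H](C)CCC[C@]1(C)CC[C@@]1(C)CCC(Br)=CO1 | intermediate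
22 | dimethyl squarate | COC1=C(OC)C(=O)C1=O | starting material
23 | 4-hydroxy-2,3-dimethoxycyclobut-2-en-1-one (racemic) | COC1=C(OC)C(=O)C1O | intermediate (not isolated)
24 | 3-methoxycyclobut-3-ene-1,2-dione | COC1=CC(=O)C1=O | intermediate
25 | 5-lithio derivative of 21 | C=C1[C@H](C)CCC[C@]1(C)CC[C@@]1(C)CCC([Li])=CO1 | intermediate (not isolated)
26 | 4-hydroxy-3-methoxy-4-[(2S)-2-(A-ethyl)-2-methyl-3,4-dihydro-2H-pyran-5-yl]cyclobut-2-en-1-one (either carbinol epimer) | C=C1[C@H](C)CCC[C@]1(C)CC[C@@]1(C)CCC(=CO1)C1(O)C(OC)=CC1=O | intermediate (key-step precursor)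
27 | (3Z)-4-hydroxy-3-methoxy-4-[(2S)-2-(A-ethyl)-2-methyl-3,4-dihydro-2H-pyran-5-yl]buta-1,3-dien-1-one | C=C1[C@H](C)CCC[C@]1(C)CC[C@@]1(C)CCC(=CO1)/C(O)=C(OC)\C=C=O | intermediate (not isolated)
28 | (2S)-2-(A-ethyl)-5-hydroxy-6-methoxy-2-methyl-2,3,4,8a-tetrahydrochromen-8-one (C8a unassigned) | C=C1[C@H](C)CCC[C@]1(C)CC[C@@]1(C)CCC2=C(O)C(OC)=CC(=O)C2O1 | intermediate (not isolated)
29 | (2S)-2-(A-ethyl)-6-methoxy-2-methyl-3,4-dihydro-2H-chromene-5,8-diol | C=C1[C@H](C)CCC[C@]1(C)CC[C@@]1(C)CCc2c(O1)c(O)cc(OC)c2O | intermediate (key-step product)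
30 | (2S)-5,8-bis{[tert-butyl(dimethyl)silyl]oxy}-2-(A-ethyl)-6-methoxy-2-methyl-3,4-dihydro-2H-chromene | C=C1[C@H](C)CCC[C@]1(C)CC[C@@]1(C)CCc2c(O1)c(O[Si](C)(C)C(C)(C)C)cc(OC)c2O[Si](C)(C)C(C)(C)C | intermediate
31 | (2S)-5,8-bis{[tert-butyl(dimethyl)silyl]oxy}-2-(A-ethyl)-6-methoxy-2-methyl-2H-chromene | C=C1[C@H](C)CCC[C@]1(C)CC[C@@]1(C)C=Cc2c(O1)c(O[Si](C)(C)C(C)(C)C)cc(OC)c2O[Si](C)(C)C(C)(C)C | intermediate
32 | (2S)-2-(A-ethyl)-6-methoxy-2-methyl-2H-chromene-5,8-diol | C=C1[C@H](C)CCC[C@]1(C)CC[C@@]1(C)C=Cc2c(O1)c(O)cc(OC)c2O | intermediate (not isolated)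
33 | metachromin E, (2S)-2-{2-[(1R,3R)-1,3-dimethyl-2-methylidenecyclohexyl]ethyl}-6-methoxy-2-methyl-2H-chromene-5,8-dione | C=C1[C@H](C)CCC[C@]1(C)CC[C@@]1(C)C=CC2=C(O1)C(=O)C=C(OC)C2=O | target

**Step count and risks**

Total: 17 steps. Longest linear sequence: 16 steps (steps 1–11 and 13–17); step 12 is a one-step branch.

Risk 1, step 8. Facial discrimination between the methyl group and the primary alkyl arm of ketone 13 may be too weak, or the sense of induction may be opposite to that assumed, giving C2 epimers that would be hard to separate because the ring A centres are remote. The fallback sets out from 13 and comes back at 15, with the carbinol set by a reagent-controlled epoxidation of known facial sense. Horner–Wadsworth–Emmons olefination of 13 (triethyl phosphonoacetate, NaH, THF) and removal of the minor Z isomer gives ethyl (2E)-5-[(1R,3R)-1,3-dimethyl-2-methylidenecyclohexyl]-3-methylpent-2-enoate F1. Reduction with i-Bu2AlH gives the allylic alcohol (2E)-5-[(1R,3R)-1,3-dimethyl-2-methylidenecyclohexyl]-3-methylpent-2-en-1-ol F2, a geraniol analogue. Sharpless asymmetric epoxidation (Ti(O-i-Pr)4, L-(+)-diethyl tartrate, t-BuOOH, 4 Å sieves, CH2Cl2, −20 °C) should give the (2S,3S)-epoxy alcohol F3. NaAlH2(OCH2CH2OMe)2 opens the epoxide at C2 to the (3S)-1,3-diol F4, whose tertiary carbinol has the configuration of 15. Oxidation of the primary alcohol alone (TEMPO, PhI(OAc)2) gives the β-hydroxy aldehyde F5, and Wittig methylenation (Ph3P=CH2 from Ph3PCH3Br and KN(SiMe3)2, −78 °C) gives 15.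

Risk 2, step 6. The methylene reagent may add too slowly to the doubly α-branched ketone, or enolisation during the reaction may epimerise the CH(CH3) centre toward the more stable cis-dimethyl ketone. The fallback sets out from octalone 7 and comes back at 13, and it methylenates with an addition/elimination sequence on a substrate that has no ester. MeLi (Et2O, −78 °C) adds 1,2 to 7 to give the tertiary allylic alcohol (4aR,8R)-2,4a,8-trimethyl-2,3,4,4a,5,6,7,8-octahydronaphthalen-2-ol F6 (either C2 epimer). Ozonolysis (O3, CH2Cl2/MeOH, −78 °C; Me2S) gives the α-hydroxy aldehyde 4-(oxo-A)-2-hydroxy-2-methylbutanal F7, which NaIO4 in aqueous THF cleaves to the trans-diketone (2R,6R)-2,6-dimethyl-2-(3-oxobutyl)cyclohexan-1-one F8. Only the unhindered methyl ketone is ketalised (1,2-bis(trimethylsilyloxy)ethane, cat. Me3SiOTf, CH2Cl2, −78 °C) to give the dioxolane F9. Peterson olefination follows: Me3SiCH2Li with CeCl3 adds to the ring ketone to give the β-hydroxysilane F10, and KH in THF eliminates it to the ketal alkene 2-(A-ethyl)-2-methyl-1,3-dioxolane F11. Pyridinium tosylate in wet acetone then releases 13.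

Risk 3, step 16. DDQ may oxidise the very electron-rich bis-silyloxy arene by electron transfer (oxidative desilylation, ring oxidation) faster than it abstracts hydride from C4, or prolonged heating may erode C2 through chromene ring opening. The fallback sets out from 29 and comes back at 33, and it moves the dehydrogenation to the quinone oxidation level so that no protecting group is needed. Ag2O (Et2O, MgSO4, rt) oxidises 29 to the chroman quinone (2S)-2-(A-ethyl)-6-methoxy-2-methyl-3,4-dihydro-2H-chromene-5,8-dione F12. DDQ (benzene, 80 °C, dark) then dehydrogenates C3–C4 of this dihydropyrano-quinone, the conversion known for dihydropyrano-fused naphthoquinones of the lapachone type, and gives 33 directly; steps 15 and 17 fall away.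

**Further compounds**

F1 | step 8 | ethyl (2E)-5-[(1R,3R)-1,3-dimethyl-2-methylidenecyclohexyl]-3-methylpent-2-enoate | C=C1[C@H](C)CCC[C@]1(C)CC/C(C)=C/C(=O)OCC
F2 | step 8 | (2E)-5-[(1R,3R)-1,3-dimethyl-2-methylidenecyclohexyl]-3-methylpent-2-en-1-ol | C=C1[C@H](C)CCC[C@]1(C)CC/C(C)=C/CO
F3 | step 8 | [(2S,3S)-3-(A-ethyl)-3-methyloxiran-2-yl]methanol | C=C1[C@H](C)CCC[C@]1(C)CC[C@]2(C)O[C@H]2CO
F4 | step 8 | (3S)-5-[(1R,3R)-1,3-dimethyl-2-methylidenecyclohexyl]-3-methylpentane-1,3-diol | C=C1[C@H](C)CCC[C@]1(C)CC[C@](C)(O)CCO
F5 | step 8 | (3S)-5-[(1R,3R)-1,3-dimethyl-2-methylidenecyclohexyl]-3-hydroxy-3-methylpentanal | C=C1[C@H](C)CCC[C@]1(C)CC[C@](C)(O)CC=O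
F6 | step 6 | (4aR,8R)-2,4a,8-trimethyl-2,3,4,4a,5,6,7,8-octahydronaphthalen-2-ol | CC1(O)C=C2[C@H](C)CCC[C@]2(C)CC1
F7 | step 6 | 4-[(1R,3R)-1,3-dimethyl-2-oxocyclohexyl]-2-hydroxy-2-methylbutanal | O=C1[C@H](C)CCC[C@]1(C)CCC(C)(O)C=O
F8 | step 6 | (2R,6R)-2,6-dimethyl-2-(3-oxobutyl)cyclohexan-1-one | O=C1[C@H](C)CCC[C@]1(C)CCC(C)=O
F9 | step 6 | (2R,6R)-2,6-dimethyl-2-[2-(2-methyl-1,3-dioxolan-2-yl)ethyl]cyclohexan-1-one | O=C1[C@H](C)CCC[C@]1(C)CCC2(C)OCCO2
F10 | step 6 | (2R,6R)-2,6-dimethyl-2-[2-(2-methyl-1,3-dioxolan-2-yl)ethyl]-1-[(trimethylsilyl)methyl]cyclohexan-1-ol (C1 unassigned) | C[Si](C)(C)CC1(O)[C@H](C)CCC[C@]1(C)CCC2(C)OCCO2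
F11 | step 6 | 2-{2-[(1R,3R)-1,3-dimethyl-2-methylidenecyclohexyl]ethyl}-2-methyl-1,3-dioxolane | C=C1[C@H](C)CCC[C@]1(C)CCC2(C)OCCO2
F12 | step 16 | (2S)-2-{2-[(1R,3R)-1,3-dimethyl-2-methylidenecyclohexyl]ethyl}-6-methoxy-2-methyl-3,4-dihydro-2H-chromene-5,8-dione | C=C1[C@H](C)CCC[C@]1(C)CC[C@@]1(C)CCC2=C(O1)C(=O)C=C(OC)C2=O
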